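A bench chemist looking at the violet flask reaches first for the limiting reagent, and we do the same.

the same everywhere: substrate 14 mM; gas 1.6 mM (held)

|  | first nucleophile | temperature | remark | time |
|---|---|---|---|---|
| violet | 0.80 equiv | 0 °C | the very flask that is asked about, followed so far |  |
| amber | 1.2 equiv | −15 °C | run made earlier |  |
| flask | 0.800 equiv | 0 °C |  | 15 h |

| run | time / min | target / % |
|---|---|---|
| violet | 90.0 | 17.7 |
| violet | 180 | 17.6 |
| violet | 300 | 17.7 |
| violet | 360 | 17.7 |
| violet | 480 | 18.5 |
| violet | 600 | 18.5 |
| amber | 6.00 | 0.9 |
| amber | 10.0 | 0.1 |
| amber | 15.0 | 0.6 |
| amber | 25.0 | 1.5 |
| amber | 40.0 | 0.4 |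
| amber | 80.0 | 0 |

(scatter of a reading: 0.5 percentage points)

- gamma: change nothing and wait 30 h more
- delta: at 15 h raise the temperature by 15 K, then wait 30 h
- beta: at 15 h add substrate, 50.0 % of the amount charged, then wait 30 h
- epsilon: at 15 h add first nucleophile, 100 % of the amount charged, then wait 30 h

- what is added takes up no volume worth counting
- at the start none of the gas is in solution
- a reading or a percentage of target counts all its forms, free or not

- target, in percent of the substrate first charged, at 15 h
- the option that brings most further target ("none" if no option brings more than 2 percentage points) (gamma / delta / beta / epsilon / none)
- target present, in percent of the substrate first charged, after delta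
- target present, in percent of the substrate first charged, after beta

The rule of thumb says that target stops where the smaller charge stops. If one first nucleophile makes one target, the violet charge of 0.800 equiv allows 80.0 % of the substrate. We first read where the violet flask stands, treating the late rise as a small correction to a flat line. The last two readings lie 0.82 percentage points above the first four, with each reading good to 0.5 points, so we do not follow that step as a trend. The mean of the six, 18.0 %, is our reckoning for 15 h.

Now we hold this plateau against the allowance. Target at the plateau, divided by what the limiting charge allows, is the charge efficiency 22.4 %. Near one, the rule of thumb explains the stop. At this value it does not, and the violet readings, which follow target, do not say which partner is missing. The amber run, colder and richer in first nucleophile, reads no higher than 1.5 %, and that does not tell us either. So for the violet flask we leave the choice among the options open, since no reading shows whether substrate is still there at 15 h.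

The forecast gives 18.2 %, a little above our mean, with 18.6 % after delta and 18.5 % after beta. It names epsilon, taking as the likeliest cause that “the first nucleophile was used up”.

The flask gives 17.8 %, 17.8 % after delta and 17.9 % after beta, and the best option is none.

    substrate ⇌ intermediate (K = 0.157, k = 7.37 × 10⁻⁴ /s, Ea = 80.0 kJ/mol, ΔH = 4.00 kJ/mol)
    first nucleophile + intermediate → target (k = 20.7 /M/s, Ea = 49.0 kJ/mol)
    second nucleophile + intermediate → other capture product (k = 3420 /M/s, Ea = 13.0 kJ/mol)
    crystals ⇌ target, rate k4*(cs4 - [target]) while solid is left; crystals form when [target] > cs4 (solubility = 12.0 mM, k = 0.0159 /s)
    gas ⇌ second nucleophile, rate k5*(csat - [second nucleophile]) (kL = 0.00346 /s)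
    2 first nucleophile → self-condensation product (k = 0.0548 /M/s, Ea = 35.0 kJ/mol)
    (constants at 0 °C)

In this flask, the conversion of substrate into intermediate had 98 % of its turnover up to 15 h behind it by 90.0 min, while second nucleophile stood at 1.53 mM and other capture product had reached 80.3 % against 17.8 % of target. At 15 h free substrate stood at 0 % and first nucleophile at 1.5 %, each of its own charge, and epsilon brought 0 points. Against our efficiency of 22.4 %, the neighbour kept at 25 °C with the same charges reached 71.5 %, an efficiency of 89.4 %, with 0 % of its first nucleophile left.

(Readings and results come from a simulation for substances that don't exist; the scatter is artificial.)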